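**Retrosynthetic overview**

- Rings: A carries OCH3, OH, the aryloxy oxygen and a CH2; B is the meta-bridged ring; C is the OH-bearing trisubstituted ring; D is the para-bridged ring. The 18-membered ring runs A–O–B–CH2CH2–C–O–D–CH2CH2–A.
- Last skeletal bond: the ring D carbon para to the ring C–O–ring D oxygen is joined to the CH2 two carbons away from ring A. A radical Truce–Smiles aryl shift from sulfur to carbon does this inside a 19-membered arenesulfonate (21 → 22), with loss of SO2.
- Enabling feature: the free phenolic oxygen of ring A (para to OCH3) is ortho to the ring A carbon that carries this CH2CH2 bridge. Ring D can therefore be parked on that oxygen as an aryl sulfonate, seven atoms from the terminal CH2, and the aryl transfer returns the oxygen as the free OH of the target.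
- The same sulfonyl group first activates a para fluorine for the SNAr macro-etherification (ring C–O–ring D) that builds the temporary ring. Ring A comes from isovanillin (Claisen, Ullmann, Baeyer–Villiger); the B–C bibenzyl comes from a Wittig/diimide sequence.
- Order of ring formation: 19-membered sulfonate ring (step 10), then contraction to the 18-membered ring (step 13); benzyl hydrogenolysis ends the route.

Key step: step 13

Remark: the target has no stereocentre and no stereogenic double bond; compounds 1, 3, 7, 8 and 14 are taken as commercial.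

**Route**

Step 1
Reactants: 1 4-(benzyloxy)-3-hydroxybenzaldehyde
Product: 2 4-(benzyloxy)-3-(methoxymethoxy)benzaldehyde
Conditions: MOMCl, iPr2NEt, CH2Cl2, 0 °C to rt
Reagents that add atoms: chloromethyl methyl ether (MOMCl), COCCl
Why: O-alkylation of the only phenol masks the ring C oxygen that must stay inert until the macro-etherification.

Step 2
Reactants: 2 4-(benzyloxy)-3-(methoxymethoxy)benzaldehyde; 3 (3-bromobenzyl)triphenylphosphonium bromide
Product: 5 1-(benzyloxy)-4-[2-(3-bromophenyl)ethenyl]-2-(methoxymethoxy)benzene (E/Z mixture), via ylide 4 (not isolated)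
Conditions: KOtBu, THF, 0 °C to rt
Reagents that add atoms: none
Why: Wittig olefination with the semi-stabilised benzylic ylide 4 formed in the flask; the E/Z composition does not matter because the alkene is saturated in step 3.

Step 3
Reactants: 5 1-(benzyloxy)-4-[2-(3-bromophenyl)ethenyl]-2-(methoxymethoxy)benzene
Product: 6 1-(benzyloxy)-4-[2-(3-bromophenyl)ethyl]-2-(methoxymethoxy)benzene
Conditions: TsNHNH2, NaOAc, DME/H2O, reflux
Reagents that add atoms: none
Why: Diimide reduction saturates the stilbene without touching the aryl bromide or the benzyl ether, both of which hydrogenation over palladium would endanger.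

Step 4
Reactants: 7 isovanillin (3-hydroxy-4-methoxybenzaldehyde); 8 allyl bromide
Product: 9 3-(allyloxy)-4-methoxybenzaldehyde
Conditions: K2CO3, DMF, 60 °C
Reagents that add atoms: none
Why: Williamson ether synthesis at the only phenol.

Step 5
Reactants: 9 3-(allyloxy)-4-methoxybenzaldehyde
Product: 10 2-allyl-3-hydroxy-4-methoxybenzaldehyde
Conditions: N,N-diethylaniline, 200 °C
Reagents that add atoms: none
Why: Aromatic Claisen rearrangement, in which the [3,3] shift can only reach the free ortho position next to the formyl-bearing carbon because the other ortho position carries the methoxy group.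

Step 6
Reactants: 10 2-allyl-3-hydroxy-4-methoxybenzaldehyde; 6 1-(benzyloxy)-4-[2-(3-bromophenyl)ethyl]-2-(methoxymethoxy)benzene
Product: 11 2-allyl-3-{3-[2-(4-(benzyloxy)-3-(methoxymethoxy)phenyl)ethyl]phenoxy}-4-methoxybenzaldehyde
Conditions: CuI (cat.), picolinic acid, K3PO4, DMSO, 90 °C
Reagents that add atoms: none
Why: Ullmann diaryl ether synthesis, for which the CuI/picolinic acid system is suited to doubly ortho-substituted phenols and aryl bromides and tolerates the aldehyde.

Step 7
Reactants: 11 2-allyl-3-{3-[2-(4-(benzyloxy)-3-(methoxymethoxy)phenyl)ethyl]phenoxy}-4-methoxybenzaldehyde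
Product: 13 2-allyl-3-{3-[2-(4-(benzyloxy)-3-(methoxymethoxy)phenyl)ethyl]phenoxy}-4-methoxyphenol, via formate 12 (not isolated)
Conditions: mCPBA, CH2Cl2, 0 °C to rt; then K2CO3 (cat.), MeOH, rt
Reagents that add atoms: 3-chloroperbenzoic acid (mCPBA), OOC(=O)c1cccc(Cl)c1
Why: Baeyer–Villiger oxidation of the electron-rich aldehyde (aryl migration favoured by the para methoxy group) gives formate 12, whose methanolysis frees the phenol, while the monosubstituted alkene should be epoxidised much more slowly.

Step 8
Reactants: 13 2-allyl-3-{3-[2-(4-(benzyloxy)-3-(methoxymethoxy)phenyl)ethyl]phenoxy}-4-methoxyphenol; 14 4-fluorobenzenesulfonyl chloride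
Product: 15 2-allyl-3-{3-[2-(4-(benzyloxy)-3-(methoxymethoxy)phenyl)ethyl]phenoxy}-4-methoxyphenyl 4-fluorobenzenesulfonate
Conditions: Et3N, DMAP (cat.), CH2Cl2, 0 °C to rt
Reagents that add atoms: none
Why: Sulfonylation of the only free phenol places the future ring D on the ring A oxygen through sulfur.

Step 9
Reactants: 15 2-allyl-3-{3-[2-(4-(benzyloxy)-3-(methoxymethoxy)phenyl)ethyl]phenoxy}-4-methoxyphenyl 4-fluorobenzenesulfonate
Product: 16 2-allyl-3-{3-[2-(4-(benzyloxy)-3-hydroxyphenyl)ethyl]phenoxy}-4-methoxyphenyl 4-fluorobenzenesulfonate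
Conditions: conc. HCl (cat.), MeOH/THF, 45 °C
Reagents that add atoms: none
Why: Acid-catalysed acetal exchange removes the MOM group, while the aryl sulfonate, aryl fluoride, benzyl ether and allyl group are stable to acid.

Step 10
Reactants: 16 2-allyl-3-{3-[2-(4-(benzyloxy)-3-hydroxyphenyl)ethyl]phenoxy}-4-methoxyphenyl 4-fluorobenzenesulfonate
Product: 17 19-membered macrocyclic sulfonate (ring A O–SO2–ring D, ring D para-O–ring C; allyl on ring A, benzyl ether on ring C)
Conditions: Cs2CO3, DMF, 70 °C, syringe-pump addition, 2 mM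
Reagents that add atoms: none
Why: Intramolecular SNAr (addition–elimination through a Meisenheimer adduct) in which the ring C phenoxide displaces the fluoride para to the sulfonyl group, with high dilution favouring the 19-membered ring over oligomers.

Step 11
Reactants: 17 19-membered macrocyclic sulfonate with allyl group
Product: 20 macrocyclic sulfonate with 2-hydroxyethyl group on ring A, via diol 18 (not isolated), via aldehyde 19 (not isolated)
Conditions: OsO4 (cat.), NaIO4, 2,6-lutidine, dioxane/H2O, rt; extractive work-up; then NaBH4, MeOH, 0 °C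
Reagents that add atoms: sodium periodate, [Na+].[O-]I(=O)(=O)=O (terminal oxidant; the new oxygen is delivered through OsO4, O=[Os](=O)(=O)=O)
Why: Lemieux–Johnson cleavage of the terminal alkene followed by borohydride reduction shortens the allyl group to the 2-hydroxyethyl group, and the carbinol stereocentre of diol 18 (racemic) is destroyed in the cleavage.

Step 12
Reactants: 20 macrocyclic sulfonate with 2-hydroxyethyl group
Product: 21 macrocyclic sulfonate with 2-iodoethyl group on ring A
Conditions: I2, PPh3, imidazole, CH2Cl2, 0 °C to rt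
Reagents that add atoms: iodine, II
Why: Appel iodination of the primary alcohol under near-neutral conditions that leave the aryl sulfonate untouched.

Step 13
Reactants: 21 macrocyclic sulfonate with 2-iodoethyl group
Product: 22 ring C O-benzyl ether of the target (18-membered ring, free OH on ring A)
Conditions: Bu3SnH (syringe pump), AIBN (cat.), PhH, 80 °C, 2 mM
Reagents that add atoms: none
Why: Proposed new method: iodine abstraction by the tin radical gives the primary 2-arylethyl radical, which adds to the sulfur-bearing carbon of ring D (ipso attack through a seven-membered spiro transition state, the 1,6 mode); the spiro cyclohexadienyl radical re-aromatises by C–S scission, the aryloxysulfonyl radical loses SO2, and the ring A phenoxyl radical takes hydrogen from Bu3SnH to carry the chain. The closest known reaction type is the radical Truce–Smiles rearrangement of arenesulfonates and arenesulfonamides (1,4 and 1,5 aryl shifts from sulfur to a carbon radical with loss of SO2); new here are the 1,6 mode and its use as a ring contraction of a macrocyclic sulfonate. The 18-membered ring is closed by this aryl transfer from sulfur to carbon: S, O and the oxygen-bearing ring A carbon leave the ring path of the 19-membered sulfonate and the two CH2 carbons enter it; no stereocentre is formed. The step needs ipso attack at ring D to outrun hydrogen transfer from the stannane and ipso attack at the ring B carbon of the neighbouring diaryl ether (six-membered transition state); the sulfonyl group makes the ring D ipso carbon the best acceptor for the nucleophilic alkyl radical and makes that path irreversible through SO2 loss, and slow stannane addition at high dilution keeps reduction back.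

Step 14
Reactants: 22 ring C O-benzyl ether of the target
Product: 23 target macrocycle CNP0179896.0
Conditions: H2 (1 atm), 10% Pd/C, EtOAc/MeOH, rt
Reagents that add atoms: none
Why: Hydrogenolysis of the benzyl ether frees the ring C phenol, and no other group in 22 is reducible under these conditions.

**Compound list**

1 | 4-(benzyloxy)-3-hydroxybenzaldehyde | O=Cc1ccc(OCc2ccccc2)c(O)c1 | starting material
2 | 4-(benzyloxy)-3-(methoxymethoxy)benzaldehyde | O=Cc1ccc(OCc2ccccc2)c(OCOC)c1 | intermediate
3 | (3-bromobenzyl)triphenylphosphonium bromide | [Br-].Brc1cccc(C[P+](c2ccccc2)(c2ccccc2)c2ccccc2)c1 | starting material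
4 | (3-bromobenzylidene)triphenylphosphorane (ylide, not isolated) | Brc1cccc(C=P(c2ccccc2)(c2ccccc2)c2ccccc2)c1 | intermediate
5 | 1-(benzyloxy)-4-[2-(3-bromophenyl)ethenyl]-2-(methoxymethoxy)benzene (E/Z mixture) | COCOc1cc(C=Cc2cccc(Br)c2)ccc1OCc1ccccc1 | intermediate
6 | 1-(benzyloxy)-4-[2-(3-bromophenyl)ethyl]-2-(methoxymethoxy)benzene | COCOc1cc(CCc2cccc(Br)c2)ccc1OCc1ccccc1 | intermediate
7 | isovanillin (3-hydroxy-4-methoxybenzaldehyde) | COc1ccc(C=O)cc1O | starting material
8 | allyl bromide | C=CCBr | starting material
9 | 3-(allyloxy)-4-methoxybenzaldehyde | C=CCOc1cc(C=O)ccc1OC | intermediate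
10 | 2-allyl-3-hydroxy-4-methoxybenzaldehyde | C=CCc1c(C=O)ccc(OC)c1O | intermediate
11 | 2-allyl-3-{3-[2-(4-(benzyloxy)-3-(methoxymethoxy)phenyl)ethyl]phenoxy}-4-methoxybenzaldehyde | C=CCc1c(C=O)ccc(OC)c1Oc1cccc(CCc2ccc(OCc3ccccc3)c(OCOC)c2)c1 | intermediate
12 | aryl formate of 13 (not isolated) | C=CCc1c(OC=O)ccc(OC)c1Oc1cccc(CCc2ccc(OCc3ccccc3)c(OCOC)c2)c1 | intermediate
13 | 2-allyl-3-{3-[2-(4-(benzyloxy)-3-(methoxymethoxy)phenyl)ethyl]phenoxy}-4-methoxyphenol | C=CCc1c(O)ccc(OC)c1Oc1cccc(CCc2ccc(OCc3ccccc3)c(OCOC)c2)c1 | intermediate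
14 | 4-fluorobenzenesulfonyl chloride | O=S(=O)(Cl)c1ccc(F)cc1 | starting material
15 | 4-fluorobenzenesulfonate of 13 | C=CCc1c(OS(=O)(=O)c2ccc(F)cc2)ccc(OC)c1Oc1cccc(CCc2ccc(OCc3ccccc3)c(OCOC)c2)c1 | intermediate
16 | 4-fluorobenzenesulfonate with free ring C phenol | C=CCc1c(OS(=O)(=O)c2ccc(F)cc2)ccc(OC)c1Oc1cccc(CCc2ccc(OCc3ccccc3)c(O)c2)c1 | intermediate
17 | 19-membered macrocyclic sulfonate, allyl on ring A | C=CCc1c2ccc(OC)c1Oc1cccc(c1)CCc1ccc(OCc3ccccc3)c(c1)Oc1ccc(cc1)S(=O)(=O)O2 | intermediate
18 | macrocyclic sulfonate, 2,3-dihydroxypropyl on ring A (racemic, not isolated) | OCC(O)Cc1c2ccc(OC)c1Oc1cccc(c1)CCc1ccc(OCc3ccccc3)c(c1)Oc1ccc(cc1)S(=O)(=O)O2 | intermediate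
19 | macrocyclic sulfonate, 2-oxoethyl on ring A (not isolated) | O=CCc1c2ccc(OC)c1Oc1cccc(c1)CCc1ccc(OCc3ccccc3)c(c1)Oc1ccc(cc1)S(=O)(=O)O2 | intermediate
20 | macrocyclic sulfonate, 2-hydroxyethyl on ring A | OCCc1c2ccc(OC)c1Oc1cccc(c1)CCc1ccc(OCc3ccccc3)c(c1)Oc1ccc(cc1)S(=O)(=O)O2 | intermediate
21 | macrocyclic sulfonate, 2-iodoethyl on ring A | ICCc1c2ccc(OC)c1Oc1cccc(c1)CCc1ccc(OCc3ccccc3)c(c1)Oc1ccc(cc1)S(=O)(=O)O2 | intermediate
22 | ring C O-benzyl ether of the target | COc1ccc(O)c2c1Oc1cccc(c1)CCc1ccc(OCc3ccccc3)c(c1)Oc1ccc(cc1)CC2 | intermediate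
23 | target CNP0179896.0 | COc1ccc(O)c2c1Oc1cccc(c1)CCc1ccc(O)c(c1)Oc1ccc(cc1)CC2 | target

**Step count**

Total: 14 steps. Longest linear sequence: 12 steps (1 → 23 through steps 1–3 and 6–14).

**Steps most likely to fail**

Step 13 (Proposed new method). The primary alkyl radical may be reduced by the stannane before it reaches the ring D ipso carbon, may transfer ring B from the ether oxygen instead, or the phenoxyl radical may fail to propagate the chain. The fallback closes the same aryl–CH2 bond by known cross-coupling and sets out from 13.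
- O-Benzylation (BnBr, K2CO3, DMF) would give the ring A benzyl ether F1.
- Acid methanolysis of the MOM group would give the ring C phenol F2.
- A CuI/picolinic acid Ullmann coupling with 1-bromo-4-iodobenzene (iodide-selective) would give the 4-bromophenyl ether F3, which already holds the ring C–O–ring D ether.
- Lemieux–Johnson cleavage, through the diol F4 and the aldehyde F5, and NaBH4 reduction would give the alcohol F6.
- Appel iodination would give the iodide F7, and zinc insertion (Zn dust, LiCl, THF) the alkylzinc iodide F8.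
- An intramolecular Negishi coupling (Pd(OAc)2, SPhos, THF, high dilution) would give the macrocyclic bis(benzyl ether) F9.
- Hydrogenolysis (H2, Pd/C) of both benzyl ethers comes back to the route at 23.

Step 10. Fluoride displacement may be slow enough for intermolecular etherification to give oligomers, or for the phenoxide to attack sulfur and move the sulfonyl group between the two phenol oxygens. The fallback forms the same C–O bond by copper catalysis on an aryl iodide and sets out from 13.
- Sulfonylation with 4-iodobenzenesulfonyl chloride (Et3N, DMAP) would give the 4-iodobenzenesulfonate F10.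
- MOM cleavage (HCl, MeOH) would give the phenol F11.
- An intramolecular Ullmann etherification (CuI, N,N-dimethylglycine, Cs2CO3, dioxane, 90 °C, high dilution), in which the C–O bond forms through copper insertion into the C–I bond and not through addition–elimination, comes back to the route at 17.

Step 6. C–O coupling at the doubly ortho-substituted phenol may be slow, so that protodebromination of 6 or base-induced migration of the allyl double bond takes over. The fallback reverses the order of ether formation and allyl introduction and sets out from 7 and 6.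
- Ullmann coupling of the unhindered phenol 7 with bromide 6 (CuI, picolinic acid, K3PO4, DMSO) would give the diaryl ether aldehyde F12.
- Masking the formyl group in the flask as the α-amino alkoxide (lithium N,N,N′-trimethylethylenediamide, THF) and ortho-lithiation with n-BuLi, at the carbon flanked by the masked formyl group and the aryloxy oxygen, would give the lithiated amino alkoxide F13.
- Allylation with allyl bromide 8 and aqueous work-up, which releases the aldehyde, comes back to the route at 11.

**Further compounds**

F1 | step 13 | ring A benzyl ether of 13 | C=CCc1c(OCc2ccccc2)ccc(OC)c1Oc1cccc(CCc2ccc(OCc3ccccc3)c(OCOC)c2)c1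
F2 | step 13 | ring C phenol (ring A benzyl ether, MOM removed) | C=CCc1c(OCc2ccccc2)ccc(OC)c1Oc1cccc(CCc2ccc(OCc3ccccc3)c(O)c2)c1
F3 | step 13 | 4-bromophenyl ether of F2 | C=CCc1c(OCc2ccccc2)ccc(OC)c1Oc1cccc(CCc2ccc(OCc3ccccc3)c(Oc3ccc(Br)cc3)c2)c1
F4 | step 13 | diol from F3 (racemic, not isolated) | OCC(O)Cc1c(OCc2ccccc2)ccc(OC)c1Oc1cccc(CCc2ccc(OCc3ccccc3)c(Oc3ccc(Br)cc3)c2)c1
F5 | step 13 | aldehyde from F4 (not isolated) | O=CCc1c(OCc2ccccc2)ccc(OC)c1Oc1cccc(CCc2ccc(OCc3ccccc3)c(Oc3ccc(Br)cc3)c2)c1
F6 | step 13 | alcohol (2-hydroxyethyl on ring A) | OCCc1c(OCc2ccccc2)ccc(OC)c1Oc1cccc(CCc2ccc(OCc3ccccc3)c(Oc3ccc(Br)cc3)c2)c1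
F7 | step 13 | iodide (2-iodoethyl on ring A) | ICCc1c(OCc2ccccc2)ccc(OC)c1Oc1cccc(CCc2ccc(OCc3ccccc3)c(Oc3ccc(Br)cc3)c2)c1
F8 | step 13 | alkylzinc iodide from F7 (not isolated) | I[Zn]CCc1c(OCc2ccccc2)ccc(OC)c1Oc1cccc(CCc2ccc(OCc3ccccc3)c(Oc3ccc(Br)cc3)c2)c1
F9 | step 13 | macrocyclic bis(benzyl ether) of the target | COc1ccc(OCc3ccccc3)c2c1Oc1cccc(c1)CCc1ccc(OCc3ccccc3)c(c1)Oc1ccc(cc1)CC2
F10 | step 10 | 4-iodobenzenesulfonate of 13 | C=CCc1c(OS(=O)(=O)c2ccc(I)cc2)ccc(OC)c1Oc1cccc(CCc2ccc(OCc3ccccc3)c(OCOC)c2)c1
F11 | step 10 | 4-iodobenzenesulfonate with free ring C phenol | C=CCc1c(OS(=O)(=O)c2ccc(I)cc2)ccc(OC)c1Oc1cccc(CCc2ccc(OCc3ccccc3)c(O)c2)c1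
F12 | step 6 | 3-{3-[2-(4-(benzyloxy)-3-(methoxymethoxy)phenyl)ethyl]phenoxy}-4-methoxybenzaldehyde | O=Cc1ccc(OC)c(Oc2cccc(CCc3ccc(OCc4ccccc4)c(OCOC)c3)c2)c1
F13 | step 6 | ortho-lithiated α-amino alkoxide of F12 (racemic at the carbinol carbon, not isolated) | [Li]c1c(C(O[Li])N(C)CCN(C)C)ccc(OC)c1Oc1cccc(CCc2ccc(OCc3ccccc3)c(OCOC)c2)c1
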